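The midnight run got twice the substrate of the dawn run, and I follow the dawn flask on to 15 d.

| flask | substrate | remark | time |
|---|---|---|---|
| dawn | 0.050 M | the very flask that is asked about, followed so far |  |
| midnight | 0.10 M | run made earlier |  |
| flask | 0.050 M |  | 15 d |

| run | time / d | isomer of the product / % | target / % |
|---|---|---|---|
| dawn | 0.625 | 68.4 | 26.4 |
| dawn | 1.67 | 70.8 | 27.6 |
| dawn | 3.00 | 70.4 | 27.8 |
| dawn | 5.00 | 69.9 | 27.7 |
| midnight | 2.50 | 46.2 | 53.2 |
| midnight | 5.00 | 38.7 | 62.2 |
| midnight | 8.00 | 35.6 | 63.5 |
| midnight | 10.0 | 35.0 | 65.3 |

(standard deviation of a reading: 1 percentage point)

- share of isomer of the product in isomer of the product plus target at 10 min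
- share of isomer of the product in isomer of the product plus target at 8.0 h
- share of isomer of the product in isomer of the product plus target at 15 d
- which of isomer of the product and target there is more of at 15 d

- amounts and yields of target count crystals too
- given per volume of solution although it is solid: crystals
- what may be going on: isomer of the product <-> substrate; substrate <-> target; target <-> isomer of the product; crystals <-> target

What looks wrong is this: the last midnight reading has isomer at 35.0% of the charge, half the 69.9% of the last dawn reading. Steps that are all first order keep fractions of the charge at a given time when the charge alone changes, and the dawn readings stand level within their scatter from 1.67 d on, so these two numbers do not go together. I multiply each fraction by its charge: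

midnight: 35.0% × 0.10 M = 0.0350 M

dawn: 69.9% × 0.050 M = 0.0350 M

The two now agree within the scatter of the readings. I call this reading the isomer plateau, the concentration at which isomer comes to rest late in a run with crystals of target. I take dissolved target to be held at its solubility limit once crystals stand, with isomer tied to it at rest, so the late isomer fraction is the plateau over the charge. Now I reckon the dawn flask at both ends:

early, first reading: share = 72.2%

late: isomer fraction = 70.0%; with target at 27.7%, share = 71.6%

The ends nearly meet, so I join them with a flat line near that share, though 10 min lies before any reading.

The forecast gives 72.5% at 10 min (68.5% to 76.5%), 72.3% at 8.0 h (69.5% to 75%) and 71.5% at 15 d (69.5% to 73%), with isomer of the product ahead, holding of the dawn flask that “it sits almost exactly at saturation”.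

The dawn flask gives 70.7% at 10 min, 71.9% at 8.0 h and 71.6% at 15 d, with isomer of the product ahead.

    isomer of the product ⇌ substrate (k = 0.00120 min⁻¹)
    substrate ⇌ target (K = 2.70, k = 0.0180 min⁻¹)
    target ⇌ isomer of the product (K = 13.0, k = 2.40 × 10⁻⁴ min⁻¹)
    crystals ⇌ target, rate k4*(cs4 - [target]) while solid is left; crystals form when [target] > cs4 (solubility = 2.70 mM, k = 0.0750 min⁻¹)

At 15.0 d the dawn flask holds crystals at 22.4% of the charge, counted in its target of 27.8%. Put to use on a neighbour charged with 0.085 M, the isomer plateau gives 41.2% of that charge as isomer at 15 d. It holds 41.3%, target leads there, and its share at 15 d is 41.8%.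

(All runs are simulated on assumed constants, and the scatter is random.)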